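**Strategy.** The bicyclo[3.3.1]nonene is disconnected at C1–C2: the β-acetoxy aldehyde array (O on bridge C9, formyl on bridgehead C1) is the retron of a 2,3-epoxy-alcohol semipinacol shift. In one operation the alkenyl carbon C2 of a cis-fused hydrindane migrates from the carbinol C9 to the epoxide carbon C1, so the cyclopentene (C9, C5, C4, C3, C2) grows into the cyclohexene (C9, C5, C4, C3, C2, C1), the bridge is created, C1 becomes quaternary with its CH2OH, and C9 becomes the ketone. The precursor is a spiro-epoxy hydrindenol assembled from (R)-citronellal, methyl vinyl ketone and an allenylstannane; the citronellal-derived C8 centre relays all ring stereochemistry.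

Key step: step 13

Remark: labels C1–C9 are those of the target's bicyclo[3.3.1]non-2-ene core (C1 and C2 carry the formyl groups, C5 the methyl, C8 the side chain, C9 the acetate) and are kept for the same atoms in every intermediate ("target numbering"); commercial (R)-citronellal is assumed enantiopure.

**Route**

Step 1
Reactants: 1 (R)-citronellal; 2 methyl vinyl ketone
Product: 3 (2S)-2-[(2R)-6-methylhept-5-en-2-yl]-5-oxohexanal
Conditions: (S)-2-[diphenyl(trimethylsilyloxy)methyl]pyrrolidine (10 mol%), ethyl 3,4-dihydroxybenzoate (20 mol%), EtOH, 0 °C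
Reagents that add atoms: none
Why: Enamine Michael addition under diarylprolinol silyl ether catalysis: the catalyst blocks one face of the E-enamine, so the new α-centre (C8, target numbering) should form as S under catalyst control while the (R)-methyl centre is untouched.

Step 2
Reactants: 3 (2S)-2-[(2R)-6-methylhept-5-en-2-yl]-5-oxohexanal
Product: 4 (4S)-4-[(2R)-6-methylhept-5-en-2-yl]cyclohex-2-en-1-one
Conditions: KOH (0.1 M aq.), nBu4NOH (cat.), Et2O/THF, reflux
Reagents that add atoms: none
Why: Intramolecular aldol condensation of the methyl ketone onto the aldehyde closes the cyclohexenone, and fast ring closure under mild hydroxide conditions should outrun epimerisation of the α-branched aldehyde.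

Step 3
Reactants: 4 (4S)-4-[(2R)-6-methylhept-5-en-2-yl]cyclohex-2-en-1-one
Product: 5 (4S)-1-methyl-4-[(2R)-6-methylhept-5-en-2-yl]cyclohex-2-en-1-ol (both C1 epimers)
Conditions: MeLi, Et2O, −78 °C
Reagents that add atoms: methyllithium, [Li]C
Why: 1,2-Addition of the hard organolithium to the enone carbonyl gives the tertiary allylic alcohol; the new carbinol centre forms as a mixture, which does not matter because step 4 destroys it.

Step 4
Reactants: 5 (4S)-1-methyl-4-[(2R)-6-methylhept-5-en-2-yl]cyclohex-2-en-1-ol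
Product: 6 (6S)-3-methyl-6-[(2R)-6-methylhept-5-en-2-yl]cyclohex-2-en-1-one
Conditions: pyridinium chlorochromate (C5H5NH)[CrO3Cl], 4 Å sieves, CH2Cl2, rt
Reagents that add atoms: pyridinium chlorochromate (its oxo oxygen becomes the carbonyl oxygen), [O-][Cr](=O)(=O)Cl.c1cc[nH+]cc1
Why: Babler–Dauben oxidative 1,3-transposition: the tertiary chromate ester shifts [3,3] to the secondary allylic chromate, which is oxidised, placing the carbonyl at C1 next to C8 and the methyl on the β-carbon C5.

Step 5
Reactants: 6 (6S)-3-methyl-6-[(2R)-6-methylhept-5-en-2-yl]cyclohex-2-en-1-one; 7 allenyltributylstannane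
Product: 8 tert-butyl-dimethyl-{[(3R,6S)-3-methyl-6-[(2R)-6-methylhept-5-en-2-yl]-3-(prop-2-yn-1-yl)cyclohex-1-en-1-yl]oxy}silane
Conditions: 7 (1.5 equiv), TBSOTf (1.2 equiv), CH2Cl2, −78 °C; Et3N quench
Reagents that add atoms: tert-butyldimethylsilyl triflate, CC(C)(C)[Si](C)(C)OS(=O)(=O)C(F)(F)F
Why: Hosomi–Sakurai-type SE2' conjugate propargylation of the silyl-triflate-activated enone creates quaternary C5 and traps the enolate regiospecifically; axial attack on the half-chair that keeps the large C8 substituent equatorial should place the propargyl group cis to the side chain.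

Step 6
Reactants: 8 silyl enol ether with terminal alkyne
Product: 9 tert-butyl-{[(3R,6S)-3-(3-iodoprop-2-yn-1-yl)-3-methyl-6-[(2R)-6-methylhept-5-en-2-yl]cyclohex-1-en-1-yl]oxy}dimethylsilane
Conditions: N-iodosuccinimide, AgNO3 (10 mol%), DMF, 0 °C, dark
Reagents that add atoms: N-iodosuccinimide, O=C1CCC(=O)N1I
Why: Silver-catalysed electrophilic iodination of the terminal alkyne gives the 1-iodoalkyne; the hindered tert-butyldimethylsilyl enol ether and the trisubstituted alkene should survive at 0 °C.

Step 7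
Reactants: 9 iodoalkyne silyl enol ether
Product: 10 cis-fused 3-iodo-7a-methyl-5-[(2R)-6-methylhept-5-en-2-yl]-1,3a,5,6,7,7a-hexahydro-4H-inden-4-one (side chain trans to the 7a-methyl)
Conditions: Ph3PAuCl (10 mol%), AgBF4 (10 mol%), CH2Cl2/H2O 10:1, 40 °C
Reagents that add atoms: none
Why: Gold-catalysed 5-endo-dig carbocyclisation (Conia-ene type) of the silyl enol ether onto the activated iodoalkyne forms the C9–C2 bond and, after protodeauration and desilylation, the vinyl iodide; the three-atom tether from quaternary C5 allows only the cis ring fusion, which sets C9.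

Step 8
Reactants: 10 cis-fused iodo-hydrindenone
Product: 12 cis-fused 3a-hydroxy-3-iodo-7a-methyl-5-[(2R)-6-methylhept-5-en-2-yl]-1,3a,5,6,7,7a-hexahydro-4H-inden-4-one (hydroxyl cis to the 7a-methyl), via potassium dienolate 11 (not isolated)
Conditions: KN(SiMe3)2, THF, −78 °C; then 3-phenyl-2-(phenylsulfonyl)oxaziridine, −78 °C; AcOH quench
Reagents that add atoms: 3-phenyl-2-(phenylsulfonyl)oxaziridine, O=S(=O)(c1ccccc1)N1OC1c1ccccc1
Why: Deprotonation at the doubly activated ring-fusion carbon (α to the ketone and allylic) and α-hydroxylation of the dienolate by the N-sulfonyloxaziridine (enolate oxidation) should deliver oxygen on the face that keeps the cis ring fusion, syn to the angular methyl.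

Step 9
Reactants: 12 α-hydroxy ketone
Product: 13 cis-fused 3-iodo-7a-methyl-4-methylidene-5-[(2R)-6-methylhept-5-en-2-yl]-1,4,5,6,7,7a-hexahydro-3aH-inden-3a-ol
Conditions: Cp2TiMe2 (3 equiv), toluene, 65 °C, dark
Reagents that add atoms: dimethyltitanocene Cp2TiMe2, [CH3-].[CH3-].[Ti+4].c1cc[cH-]c1.c1cc[cH-]c1
Why: Petasis methylenation: the thermally generated titanium methylidene is non-basic and small enough for a hindered, enolisable ketone, so the exocyclic alkene should form without epimerising C8.

Step 10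
Reactants: 13 exocyclic allylic alcohol
Product: 14 cis-fused 3-iodo-7a-methyl-5-[(2R)-6-methylhept-5-en-2-yl]-5,6,7,7a-tetrahydro-1H-spiro[indene-4,2'-oxiran]-3a-ol (epoxide oxygen cis to the 3a-hydroxyl)
Conditions: VO(acac)2 (5 mol%), tBuOOH (decane), CH2Cl2, 0 °C → rt
Reagents that add atoms: tert-butyl hydroperoxide, CC(C)(C)OO
Why: Hydroxyl-directed epoxidation: the vanadium alkoxide–peroxide complex delivers oxygen to the 1,1-disubstituted allylic alkene from the hydroxyl face, sparing the electron-poor iodoalkene and the remote trisubstituted alkene, which sets the spiro carbon with O syn to OH and anti to C2.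

Step 11
Reactants: 14 iodo epoxy alcohol
Product: 15 3-(hydroxymethyl) analogue of 14: cis-fused 3-(hydroxymethyl)-7a-methyl-5-[(2R)-6-methylhept-5-en-2-yl]-5,6,7,7a-tetrahydro-1H-spiro[indene-4,2'-oxiran]-3a-ol
Conditions: Bu3SnCH2OH (2 equiv), Pd(PPh3)4 (10 mol%), 1,4-dioxane, 90 °C
Reagents that add atoms: (tributylstannyl)methanol, CCCC[Sn](CO)(CCCC)CCCC
Why: Stille cross-coupling of the alkenyl iodide with the hydroxymethylstannane installs the future C2 formyl carbon with retention of the ring alkene, and the neutral conditions should leave the epoxy alcohol intact.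

Step 12
Reactants: 15 epoxy diol
Product: 16 3-{[tert-butyl(dimethyl)silyl]oxymethyl} analogue of 14 (tertiary hydroxyl free)
Conditions: TBSCl, imidazole, CH2Cl2, 0 °C
Reagents that add atoms: tert-butyldimethylsilyl chloride, CC(C)(C)[Si](C)(C)Cl
Why: Selective silylation of the primary allylic hydroxyl over the hindered tertiary one prevents the primary hydroxyl from opening the epoxide in step 13.

Step 13
Reactants: 16 silyl-protected spiro-epoxy hydrindenol
Product: 17 (1S,5R,8S)-2-{[tert-butyl(dimethyl)silyl]oxymethyl}-1-(hydroxymethyl)-5-methyl-8-[(2R)-6-methylhept-5-en-2-yl]bicyclo[3.3.1]non-2-en-9-one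
Conditions: BF3·OEt2 (1.1 equiv), CH2Cl2, −78 °C; NaHCO3 quench
Reagents that add atoms: none
Why: BF3 opens the spiro-epoxide at tertiary C1 while the alkenyl carbon C2, on the face opposite the epoxide oxygen, shifts from C9 to C1 through a bridged cyclopropylcarbinyl-like cation and the C9 hydroxyl collapses to the ketone; this is the semipinacol rearrangement of a 2,3-epoxy alcohol with alkenyl migration. The six-membered ring C9–C5–C4–C3–C2–C1 is closed by this 1,2-shift (ring expansion of the cyclopentene by insertion of C1, not a cyclisation), and the cyclohexane ring is carried through unchanged, so the fused bicycle becomes the bridged one. C1 is the only new stereocentre and is set by inversion at the epoxide carbon: C2 enters anti to the departing oxygen, which step 10 placed syn to the C9 hydroxyl. The selectivity needed is migration of alkenyl C2 rather than ring carbon C5 (which would contract the cyclohexane): C2 is the better migrating group through π-participation, and the conformer that aligns it with the C1–O bond, although it puts the C8 side chain axial, is freed of the allylic-type strain between an equatorial side chain and the spiro-epoxide. The epoxide must also ionise faster than the tertiary allylic alcohol and the side-chain alkene must not trap the cation; the concerted, low-temperature course should secure both.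

Step 14
Reactants: 17 bicyclic β-hydroxy ketone
Product: 19 (1S,5R,8S,9R)-1,2-bis(hydroxymethyl)-5-methyl-8-[(2R)-6-methylhept-5-en-2-yl]bicyclo[3.3.1]non-2-en-9-ol, via silyl ether diol 18 (not isolated)
Conditions: NaBH4, MeOH, 0 °C → rt; then 1 M HCl to pH 1–2, rt
Reagents that add atoms: none
Why: Hydride reduction of the bridging ketone from the less hindered side, over the unsaturated bridge (one pseudo-axial hydrogen) rather than the chair cyclohexane bridge (two axial hydrogens), should give the 9-hydroxyl syn to the saturated bridge; acidic methanol then cleaves the primary silyl ether in the same flask.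

Step 15
Reactants: 19 triol
Product: 20 (1R,5R,8S,9R)-9-hydroxy-5-methyl-8-[(2R)-6-methylhept-5-en-2-yl]bicyclo[3.3.1]non-2-ene-1,2-dicarbaldehyde
Conditions: TEMPO (20 mol%), PhI(OAc)2 (2.5 equiv), CH2Cl2, rt
Reagents that add atoms: none
Why: Oxoammonium (TEMPO)-catalysed oxidation is selective for the primary allylic and primary neopentyl alcohols over the hindered secondary one and stops at the aldehydes, neither of which can epimerise (C1 quaternary, C2 sp2).

Step 16
Reactants: 20 hydroxy dialdehyde
Product: 21 (1R,5R,8S,9R)-1,2-diformyl-5-methyl-8-[(2R)-6-methylhept-5-en-2-yl]bicyclo[3.3.1]non-2-en-9-yl acetate (CNP0299929.2)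
Conditions: Ac2O, DMAP, pyridine, rt → 40 °C
Reagents that add atoms: acetic anhydride, CC(=O)OC(C)=O
Why: DMAP-catalysed acylation of the remaining secondary alcohol; the β-acetoxy aldehyde cannot eliminate because C1 carries no hydrogen.

**Compound list**

1 | (R)-citronellal, (3R)-3,7-dimethyloct-6-enal | O=CC[C@H](C)CCC=C(C)C | starting material
2 | methyl vinyl ketone, but-3-en-2-one | CC(=O)C=C | starting material
3 | (2S)-2-[(2R)-6-methylhept-5-en-2-yl]-5-oxohexanal | O=C[C@@H](CCC(C)=O)[C@H](C)CCC=C(C)C | intermediate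
4 | (4S)-4-[(2R)-6-methylhept-5-en-2-yl]cyclohex-2-en-1-one | O=C1C=C[C@H]([C@H](C)CCC=C(C)C)CC1 | intermediate
5 | (4S)-1-methyl-4-[(2R)-6-methylhept-5-en-2-yl]cyclohex-2-en-1-ol, both C1 epimers | CC1(O)C=C[C@H]([C@H](C)CCC=C(C)C)CC1 | intermediate
6 | (6S)-3-methyl-6-[(2R)-6-methylhept-5-en-2-yl]cyclohex-2-en-1-one | CC1=CC(=O)[C@H]([C@H](C)CCC=C(C)C)CC1 | intermediate
7 | allenyltributylstannane, tributyl(propa-1,2-dien-1-yl)stannane | C=C=C[Sn](CCCC)(CCCC)CCCC | starting material
8 | tert-butyl-dimethyl-{[(3R,6S)-3-methyl-6-[(2R)-6-methylhept-5-en-2-yl]-3-(prop-2-yn-1-yl)cyclohex-1-en-1-yl]oxy}silane (propargyl cis to side chain) | C#CC[C@]1(C)C=C(O[Si](C)(C)C(C)(C)C)[C@H]([C@H](C)CCC=C(C)C)CC1 | intermediate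
9 | 3-iodopropargyl analogue of 8 | IC#CC[C@]1(C)C=C(O[Si](C)(C)C(C)(C)C)[C@H]([C@H](C)CCC=C(C)C)CC1 | intermediate
10 | cis-fused 3-iodo-7a-methyl-5-[(2R)-6-methylhept-5-en-2-yl]-1,3a,5,6,7,7a-hexahydro-4H-inden-4-one, side chain trans to 7a-methyl | IC1=CC[C@@]2(C)CC[C@@H]([C@H](C)CCC=C(C)C)C(=O)[C@@H]12 | intermediate
11 | potassium dienolate of 10 | IC1=CC[C@@]2(C)CC[C@@H]([C@H](C)CCC=C(C)C)C([O-])=C12.[K+] | intermediate (not isolated)
12 | 3a-hydroxy derivative of 10, hydroxyl cis to 7a-methyl | IC1=CC[C@@]2(C)CC[C@@H]([C@H](C)CCC=C(C)C)C(=O)[C@@]12O | intermediate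
13 | cis-fused 3-iodo-7a-methyl-4-methylidene-5-[(2R)-6-methylhept-5-en-2-yl]-1,4,5,6,7,7a-hexahydro-3aH-inden-3a-ol | IC1=CC[C@@]2(C)CC[C@@H]([C@H](C)CCC=C(C)C)C(=C)[C@@]12O | intermediate
14 | cis-fused 3-iodo-7a-methyl-5-[(2R)-6-methylhept-5-en-2-yl]-5,6,7,7a-tetrahydro-1H-spiro[indene-4,2'-oxiran]-3a-ol, epoxide O cis to OH | IC1=CC[C@@]2(C)CC[C@@H]([C@H](C)CCC=C(C)C)[C@@]3(CO3)[C@@]12O | intermediate
15 | 3-(hydroxymethyl) analogue of 14 | OCC1=CC[C@@]2(C)CC[C@@H]([C@H](C)CCC=C(C)C)[C@@]3(CO3)[C@@]12O | intermediate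
16 | 3-{[tert-butyl(dimethyl)silyl]oxymethyl} analogue of 14 | CC(C)(C)[Si](C)(C)OCC1=CC[C@@]2(C)CC[C@@H]([C@H](C)CCC=C(C)C)[C@@]3(CO3)[C@@]12O | intermediate
17 | (1S,5R,8S)-2-{[tert-butyl(dimethyl)silyl]oxymethyl}-1-(hydroxymethyl)-5-methyl-8-[(2R)-6-methylhept-5-en-2-yl]bicyclo[3.3.1]non-2-en-9-one | O=C1[C@@]2(C)CC=C(CO[Si](C)(C)C(C)(C)C)[C@]1(CO)[C@H]([C@H](C)CCC=C(C)C)CC2 | intermediate
18 | (1S,5R,8S,9R)-9-hydroxy analogue of 17 (9-OH syn to the saturated bridge) | O[C@@H]1[C@@]2(C)CC=C(CO[Si](C)(C)C(C)(C)C)[C@]1(CO)[C@H]([C@H](C)CCC=C(C)C)CC2 | intermediate (not isolated)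
19 | (1S,5R,8S,9R)-1,2-bis(hydroxymethyl)-5-methyl-8-[(2R)-6-methylhept-5-en-2-yl]bicyclo[3.3.1]non-2-en-9-ol | O[C@@H]1[C@@]2(C)CC=C(CO)[C@]1(CO)[C@H]([C@H](C)CCC=C(C)C)CC2 | intermediate
20 | (1R,5R,8S,9R)-9-hydroxy-5-methyl-8-[(2R)-6-methylhept-5-en-2-yl]bicyclo[3.3.1]non-2-ene-1,2-dicarbaldehyde | O[C@@H]1[C@@]2(C)CC=C(C=O)[C@]1(C=O)[C@H]([C@H](C)CCC=C(C)C)CC2 | intermediate
21 | (1R,5R,8S,9R)-1,2-diformyl-5-methyl-8-[(2R)-6-methylhept-5-en-2-yl]bicyclo[3.3.1]non-2-en-9-yl acetate | CC(=O)O[C@@H]1[C@@]2(C)CC=C(C=O)[C@]1(C=O)[C@H]([C@H](C)CCC=C(C)C)CC2 | target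

**Totals.** Total step count: 16. Longest linear sequence: 16 steps (1 → 21).

**Steps most likely to fail, with fallbacks**

Step 13 (key step). What may go wrong: migration of ring carbon C5 instead of alkenyl C2 from the more populated chair (ring contraction of the cyclohexane), ionisation of the tertiary allylic alcohol, or capture of the cation by the side-chain alkene. The fallback makes the migrating carbon silicon-bearing, so that it attacks C1 through a β-silyl-stabilised cation. It sets out from iodide 14: palladium-catalysed silylation with hexamethyldisilane (Pd(PPh3)4) would give the 3-trimethylsilyl epoxy alcohol F1; BF3·OEt2 or Et2AlCl at −78 °C would then give the silylated bicyclic hydroxy ketone F2; iododesilylation with N-iodosuccinimide the alkenyl iodide F3; Stille hydroxymethylation (Bu3SnCH2OH, Pd(PPh3)4) the keto diol F4; and NaBH4 reduction would come back to the route at triol 19.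

Step 5. What may go wrong: sluggish addition to the β,β-disubstituted enone, protodestannylation of the reagent, or poor facial selectivity in forming quaternary C5. The fallback sets the quaternary centre by cuprate chemistry and builds the alkyne afterwards. It sets out from enone 6: CH2=CHMgBr with CuBr·SMe2 (cat.), TBSCl and HMPA would give the 3-vinyl silyl enol ether F5; chemoselective hydroboration of the vinyl group (9-BBN, then NaBO3) the primary alcohol F6; buffered Dess–Martin oxidation the aldehyde F7; and Ohira–Bestmann homologation (dimethyl 1-diazo-2-oxopropylphosphonate, K2CO3, MeOH) would come back to the route at alkyne 8.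

Step 9. What may go wrong: thermal or Lewis-acid-induced α-ketol rearrangement of the hindered α-hydroxy ketone, or epimerisation at C8, outrunning slow carbonyl methylenation. The fallback is a low-temperature Peterson olefination. It sets out from hydroxy ketone 12: Me3SiCH2Li premixed with CeCl3 (THF, −78 °C) would give the β-hydroxysilane F8, and KH-induced elimination (THF, 0 °C) would come back to the route at allylic alcohol 13.

**Further compounds**

F1 | step 13 | 3-(trimethylsilyl) analogue of 14: cis-fused 7a-methyl-5-[(2R)-6-methylhept-5-en-2-yl]-3-(trimethylsilyl)-5,6,7,7a-tetrahydro-1H-spiro[indene-4,2'-oxiran]-3a-ol | C[Si](C)(C)C1=CC[C@@]2(C)CC[C@@H]([C@H](C)CCC=C(C)C)[C@@]3(CO3)[C@@]12O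
F2 | step 13 | 1-(hydroxymethyl)-5-methyl-8-[(2R)-6-methylhept-5-en-2-yl]-2-(trimethylsilyl)bicyclo[3.3.1]non-2-en-9-one, configuration as in 17 | O=C1[C@@]2(C)CC=C([Si](C)(C)C)[C@]1(CO)[C@H]([C@H](C)CCC=C(C)C)CC2
F3 | step 13 | 1-(hydroxymethyl)-2-iodo-5-methyl-8-[(2R)-6-methylhept-5-en-2-yl]bicyclo[3.3.1]non-2-en-9-one, configuration as in 17 | O=C1[C@@]2(C)CC=C(I)[C@]1(CO)[C@H]([C@H](C)CCC=C(C)C)CC2
F4 | step 13 | 1,2-bis(hydroxymethyl)-5-methyl-8-[(2R)-6-methylhept-5-en-2-yl]bicyclo[3.3.1]non-2-en-9-one, configuration as in 17 | O=C1[C@@]2(C)CC=C(CO)[C@]1(CO)[C@H]([C@H](C)CCC=C(C)C)CC2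
F5 | step 5 | tert-butyl-{[3-ethenyl-3-methyl-6-[(2R)-6-methylhept-5-en-2-yl]cyclohex-1-en-1-yl]oxy}dimethylsilane, vinyl cis to side chain | C=C[C@]1(C)C=C(O[Si](C)(C)C(C)(C)C)[C@H]([C@H](C)CCC=C(C)C)CC1
F6 | step 5 | 2-{3-[tert-butyl(dimethyl)silyl]oxy-1-methyl-4-[(2R)-6-methylhept-5-en-2-yl]cyclohex-2-en-1-yl}ethanol | OCC[C@]1(C)C=C(O[Si](C)(C)C(C)(C)C)[C@H]([C@H](C)CCC=C(C)C)CC1
F7 | step 5 | 2-{3-[tert-butyl(dimethyl)silyl]oxy-1-methyl-4-[(2R)-6-methylhept-5-en-2-yl]cyclohex-2-en-1-yl}acetaldehyde | O=CC[C@]1(C)C=C(O[Si](C)(C)C(C)(C)C)[C@H]([C@H](C)CCC=C(C)C)CC1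
F8 | step 9 | cis-fused 3-iodo-7a-methyl-5-[(2R)-6-methylhept-5-en-2-yl]-4-[(trimethylsilyl)methyl]-1,4,5,6,7,7a-hexahydro-3aH-indene-3a,4-diol, both C4 epimers | IC1=CC[C@@]2(C)CC[C@@H]([C@H](C)CCC=C(C)C)C(O)(C[Si](C)(C)C)[C@@]12O
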